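## The problem

CNP0178319.3 (22) is a cyclohexane (ring A) cis-fused to a γ-lactone, and the lactone is spanned a second time. The oxygen on the lactone α-carbon and the lactone γ-carbon are joined through a C(CH3)2–CH=CH unit, so a 2,2-dimethyl-2,5-dihydrooxepine bridges the five-membered ring (an oxa-bridged bicyclo[4.2.1]nonene). Ring A is numbered here C1 (acetoxy CH), C2 (CH2), C3 (methyl carbinol), C4 (oxygenated lactone α-carbon), C5 (methyl-bearing lactone β-carbon) and C6 (benzoyloxy CH); C7 is the lactone γ-CH. (Benzofuranone locants in the compound list: C1 = 5, C2 = 6, C3 = 7, C4 = 7a, C5 = 3a, C6 = 4, C7 = 3.)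

Six stereocentres must be set, five of them contiguous on ring A, and C4 and C5 are adjacent fully substituted carbons. C7 lies outside ring A: once in place it decides the face of the lactone, hence C5 and, through the cis fusion, C4. C1 can be bought and can bias C6, while C3 must come out of the ring closure itself.

The molecule is fragile. Acetate and benzoate sit on cis-vicinal oxygens and migrate under base, the C3 hydroxyl is β to the lactone carbonyl (retro-aldol, dehydration), and the ring ether is di-tertiary and allylic and ionises in acid.

The hardest single bond is the one between the C4 oxygen and the tertiary ether carbon. Once C4 is sp3 this oxygen is flanked by two fully substituted carbons and has the tertiary C3 hydroxyl as a competitor, so the ether is best made before ring A exists.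

The feature that permits this, and the key step, is that C4 and C5 with oxygen, methyl and lactone are the alkene of a 3-alkoxy-4-methylbutenolide (an O-alkylated isotetronic acid). The remaining carbons C6–C1–C2–C3 carry oxygen in the pattern of a 2-alkoxy-4-oxopentanal, so ring A is the sum of a C=C and a keto aldehyde.

## Retrosynthesis

**Oxepine alkene (22 ⇒ 21).** The ring C=C is cut first, giving diene 21 with a 1,1-dimethylallyl ether on the C4 oxygen and a vinyl group on C7. The neighbouring cut, O–C(CH3)2, would leave a tertiary hydroxyl between two quaternary carbons as the last nucleophile of the synthesis. The metathesis cut needs only two terminal alkenes that are cis on the lactone. 21 has one ring and no medium ring fewer than 22. The forward step must close a bridged seven-membered ring from two alkenes that each carry a fully substituted allylic carbon.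

**Masked alkenes (21 ⇒ 20 ⇒ 19 ⇒ 18).** The allyl ether of 21 is traced to the terminal alkyne 20 (semihydrogenation). The C7 vinyl group is traced to the terminal diol 19 and its acetonide 18 (deoxygenative olefination, hydrolysis). No skeletal bond is cut; both alkenes simply travel in masked form through the reductive key step. An allyl vinyl ether at the butenolide stage would undergo Claisen rearrangement far more easily than the propargyl ether, and the dioxolane is the glyceraldehyde remnant that sets C7 while keeping the butenolide γ-hydrogen less labile than a vinyl group would. The forward steps must hydrolyse an acetonide beside two esters and a tertiary propargylic ether, turn a 1,2-diol into an alkene, and stop a hydrogenation at the alkene.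

**Esters (18 ⇒ 17 ⇒ 16 ⇒ 15).** Acetate and benzoate are removed in the order in which the oxygens can be told apart: acetate 18 ⇒ alcohol 17 ⇒ PMB ether 16 ⇒ diol 15. In 15 the C6 hydroxyl is the only secondary one, the C1 oxygen is a PMB ether and the C3 hydroxyl is tertiary, so no further protecting group is needed. Carrying the acetate through the annulation is rejected because an α-acyloxy aldehyde loses carboxylate under SmI2.

**Ring A (15 ⇒ 7 + 14).** Ring A is cut at C5–C6 and C3–C4 into butenolide 7 and keto aldehyde 14. Among two-bond cuts of ring A this one lets each fragment keep one purchasable stereocentre (C7 in 7, C1 in 14) and brings the two quaternary carbons as an alkene. Both new bonds end on a carbinol carbon, so a ketyl addition and an aldol can make them in one flask. A cut through C4–C5 would have to join two fully substituted carbons. The simplification is from six stereocentres and two rings to two fragments of three and four steps. The forward reaction must add a samarium ketyl to a tetrasubstituted, donor-substituted alkene, which is beyond precedent.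

**Butenolide (7 ⇒ 5 + 6; 5 ⇒ 2 + 3; 2 ⇒ 1).** The O–C(tertiary) bond is cut at the enol stage, giving isotetronic acid 5 and 3-chloro-3-methylbut-1-yne 6. The enol oxygen is acidic and unhindered, the opposite of the C4 hydroxyl it later becomes. 5 is cut at the bond between the methyl-bearing carbon and the carbinol carbon into enol silane 2 and (S)-glyceraldehyde acetonide 3 (aldol, then lactonisation). 2 comes from ethyl 2-oxobutanoate 1. The aldol must be anti-selective relative to the dioxolane.

**Keto aldehyde (14 ⇒ 13 ⇒ 12 ⇒ 10 ⇒ 8 + 9).** 14 is a β-alkoxy ketone that eliminates with base, so both carbonyls are unmasked last, by ozonolysis of diene 13. 13 is the PMB ether of dienol 12, which comes by one-carbon homologation from chlorohydrin 10. 10 is made from (S)-epichlorohydrin 8 and isopropenylmagnesium bromide 9. The stereocentre is bought and never touched.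

## Roads not taken

**Alternative 1:** Ring A is cut at C4–C5 and C6–C1 into 3-hydroxy-4-methyl-2-pyrone A2 (diene) and (E)-3-benzoyloxy-2-methylacrolein A3 (dienophile). A bifunctional cinchona amine base would deprotonate A2 and steer its addition to A3, giving the lactone-bridged bicyclo[2.2.2]octene A1. In A1, C4 (hydroxyl), C5 (methyl, formyl) and C6 (benzoate) are set and C1 carries the bridging lactone oxygen.
- Merits: base-catalysed Diels–Alder reactions of 3-hydroxy-2-pyrones are an established, catalytic, enantioselective class. The bond between the two quaternary carbons and four stereocentres come from two flat achiral components, and the benzoate is in from the start.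
- Weak points: A3 is a trisubstituted, α-branched enal and also an enol ester, so it is a sluggish dienophile and can pass its benzoyl group to the amine or to A2. The lactone of A1 is tied to C1, not C7, so the formyl group must be vinylated (C7 next to a quaternary carbon, with no evident control) and the lactone moved. The C2=C3 alkene must be hydrated at C3 from a defined face. The C4 hydroxyl must still be alkylated with a tertiary carbon after it has become flanked by two quaternary carbons.
- Comparison: as a ring-forming event this road rests on firmer precedent than step 8 and needs no stoichiometric reductant; in that respect it is better. The chosen plan sets against it that C7, C1 and the C4 ether exist before ring A does, that C3 forms in the annulation, and that no oxygen has to be moved afterwards.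

**Alternative 2:** The cut is the O–C(CH3)2 bond of the oxepine, back to epoxy alcohol A5 (free C4 hydroxyl, silyl ether on C3, a (3,3-dimethyloxiranyl)methyl group on C7). Camphorsulfonic acid would activate the oxirane, and the C4 hydroxyl would attack its dimethyl-substituted carbon (7-endo) to give hydroxy oxepane A4.
- Merits: the difficult ether bond is made intramolecularly at the carbon that best carries positive charge, with no metal. Against any late intermolecular etherification this is clearly the better way.
- Weak points: the nucleophile is a tertiary hydroxyl α to a lactone carbonyl between two quaternary carbons, so hydride or methyl shift of the opened epoxide and 6-exo attack at the secondary carbon compete. The C3 hydroxyl needs its own protecting group. A4 carries a secondary hydroxyl beside the quaternary ether carbon that must be eliminated towards the CH2, which costs further steps on a carbinol prone to rearrangement. The cut says nothing about how ring A and its quaternary carbons arise.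
- Comparison: both plans accept that the C4 oxygen cannot be alkylated intermolecularly late. Alternative 2 answers with intramolecularity at the end; the chosen plan alkylates the flat, acidic enol oxygen of 5 at the start and then needs only a semihydrogenation and a metathesis. Alternative 2 has the advantage that it avoids the metathesis between two hindered alkenes (step 15).

**Alternative 3:** The cut is C1–C2 of ring A, back to aldehyde A7, which already holds lactone, oxepine and both quaternary carbons, with an isopropenyl group on C4 and the benzoyloxy acetaldehyde arm on C5. With Me2AlCl the terminal CH2 of the isopropenyl group would attack the aldehyde while a methyl hydrogen moves to oxygen (type 2 carbonyl-ene), closing ring A as the 3-methylenecyclohexanol A6.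
- Merits: a well-known, mild cyclisation on a rigid template, likely with good control at C1, and no late metathesis. In reliability of the key step this road is ahead of the chosen plan.
- Weak points: A7 already contains everything that is hard (adjacent quaternary carbons, hindered ether, bridged ring), and the cut offers no way to them. The α-benzoyloxy aldehyde can epimerise at C6 and chelate aluminium. A6 still lacks the C3 oxygen, so the exocyclic methylene must be hydrated at its substituted carbon from one face, which is not secured, before acetylation.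
- Comparison: the chosen plan is convergent, makes both quaternary carbons in its key step and sets C3 with its oxygen directly. It pays with an unprecedented annulation where Alternative 3 uses a known one.

Key step: step 8

Assumption: (S)-glyceraldehyde acetonide 3, 3-chloro-3-methylbut-1-yne 6 and isopropenylmagnesium bromide 9 (THF solution) are treated as purchasable; 3 epimerises and oligomerises on standing and would be distilled before use.

## Route

Step 1
Reactants: 1 ethyl 2-oxobutanoate
Product: 2 ethyl (Z)-2-[(trimethylsilyl)oxy]but-2-enoate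
Conditions: TMSCl, Et3N, MeCN, 0 °C → rt
Reagents that add atoms: chlorotrimethylsilane, C[Si](C)(C)Cl
Why: Soft enolisation of the α-keto ester (only C3 can enolise) and O-silylation give the conjugated 2-silyloxy enoate, a standard silyl enol ether formation. No stereocentre is formed and the alkene geometry does not matter later.

Step 2
Reactants: 2 ethyl (Z)-2-[(trimethylsilyl)oxy]but-2-enoate; 3 (S)-2,2-dimethyl-1,3-dioxolane-4-carbaldehyde
Product: 5 (5R)-5-[(4S)-2,2-dimethyl-1,3-dioxolan-4-yl]-3-hydroxy-4-methylfuran-2(5H)-one, via aldol adduct 4 (not isolated)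
Conditions: BF3·OEt2, CH2Cl2, −78 °C; then PPTS (cat.), toluene, 60 °C
Reagents that add atoms: none
Why: Mukaiyama aldol through an open transition state; BF3 cannot chelate, so attack follows the Felkin–Anh model anti to the dioxolane C–O bond and sets the new carbinol centre (R), the later C7. The methyl epimers of 4 converge when the γ-hydroxy-α-keto ester lactonises and enolises to the isotetronic acid.

Step 3
Reactants: 5 (5R)-5-[(4S)-2,2-dimethyl-1,3-dioxolan-4-yl]-3-hydroxy-4-methylfuran-2(5H)-one; 6 3-chloro-3-methylbut-1-yne
Product: 7 (5R)-5-[(4S)-2,2-dimethyl-1,3-dioxolan-4-yl]-4-methyl-3-[(2-methylbut-3-yn-2-yl)oxy]furan-2(5H)-one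
Conditions: DBU, CuCl2 (1 mol%), MeCN, −5 → 0 °C
Reagents that add atoms: none
Why: Copper-catalysed propargylic substitution: the copper acetylide of 6 ionises to an allenylidene that is captured at the tertiary carbon by the enol oxygen of 5, which is about as acidic as a phenol, the usual substrate. Attack through the methyl-bearing enol carbon would build two adjacent quaternary carbons and is not expected; the low temperature keeps the propargyl vinyl ether below the onset of [3,3] rearrangement.

Step 4
Reactants: 8 (S)-2-(chloromethyl)oxirane; 9 isopropenylmagnesium bromide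
Product: 10 (S)-1-chloro-4-methylpent-4-en-2-ol
Conditions: CuI (10 mol%), THF, −40 → −20 °C
Reagents that add atoms: none
Why: Copper-catalysed Grignard opening of the epoxide at its unsubstituted carbon. The stereocentre is not touched, so (S)-8 gives (S)-10.

Step 5
Reactants: 10 (S)-1-chloro-4-methylpent-4-en-2-ol
Product: 12 (S)-5-methylhexa-1,5-dien-3-ol, via epoxide 11 (not isolated)
Conditions: Me3S+ I−, n-BuLi, THF, −20 °C → rt
Reagents that add atoms: trimethylsulfonium iodide, C[S+](C)C.[I-]
Why: Base closes the chlorohydrin to epoxide 11; dimethylsulfonium methylide opens it at the terminal carbon and the betaine loses dimethyl sulfide after a second deprotonation (one-carbon homologation of a terminal epoxide to an allylic alcohol). The carbinol centre is again untouched.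

Step 6
Reactants: 12 (S)-5-methylhexa-1,5-dien-3-ol
Product: 13 (S)-1-methoxy-4-{[(5-methylhexa-1,5-dien-3-yl)oxy]methyl}benzene
Conditions: NaH, PMBCl, Bu4NI (cat.), THF/DMF, 0 °C → rt
Reagents that add atoms: 4-methoxybenzyl chloride, COc1ccc(CCl)cc1
Why: Williamson etherification of the secondary allylic alcohol. PMB survives SmI2 and leaves later under neutral oxidative conditions.

Step 7
Reactants: 13 (S)-1-methoxy-4-{[(5-methylhexa-1,5-dien-3-yl)oxy]methyl}benzene
Product: 14 (S)-2-[(4-methoxybenzyl)oxy]-4-oxopentanal
Conditions: O3, CH2Cl2, −78 °C; then PPh3, −78 °C → rt; used crude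
Reagents that add atoms: ozone, [O-][O+]=O
Why: Ozonolysis of both terminal alkenes with reductive work-up unmasks ketone and aldehyde in one neutral operation; the alkenes react with ozone faster than the anisyl ring. 14 is a β-alkoxy ketone prone to E1cB loss of the PMB oxide, so it is made last and not stored.

Step 8
Reactants: 7 (5R)-5-[(4S)-2,2-dimethyl-1,3-dioxolan-4-yl]-4-methyl-3-[(2-methylbut-3-yn-2-yl)oxy]furan-2(5H)-one; 14 (S)-2-[(4-methoxybenzyl)oxy]-4-oxopentanal
Product: 15 cis-fused ring A lactone with free C6 and C3 hydroxyls, C1 PMB ether, C4 1,1-dimethylpropargyl ether and C7 dioxolanyl group (systematic name in the compound list)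
Conditions: SmI2 (2.5 equiv), 7 (2 equiv), THF, −78 °C, slow addition of 14; −78 → −20 °C; then pH 7 buffer
Reagents that add atoms: none
Why: Proposed new method: SmI2 reduces the aldehyde of 14 (more easily reduced than the methyl ketone) to a samarium ketyl that adds to C5, the β-carbon of 7; the captodative C4 radical takes a second electron and the trivalent samarium enolate closes ring A by a 6-(enolexo)-exo-trig aldol onto the tethered methyl ketone. The closest known reaction type is the SmI2 ketyl–olefin coupling of aldehydes with unsaturated esters or lactones followed by samarium-enolate aldol; intermolecular addition to a tetrasubstituted 3-alkoxybutenolide has no precedent. C5: the ketyl attacks the butenolide face anti to the dioxolanyl group on C7. C6: samarium bridging the ketyl oxygen and the lactone carbonyl places the C6–O bond over the lactone ring and the chain outward, which is also the Felkin–Anh sense relative to the C1 ether, so the two controls are matched. C4: the tether reaches the enolate only from the face that carries C6, so the fusion is cis. C3: in the samarium-bridged chair the ketone oxygen is held syn to the lactone carbonyl and the methyl group is equatorial. The step needs the ketyl to add to 7 faster than it dimerises or is reduced further; slow addition of 14 to SmI2 and excess 7 secures this, and the absence of a proton source keeps the enolate alive for the aldol, which should outrun a [2,3] shift of the propargyl ether at −78 °C.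

Step 9
Reactants: 15 ring A lactone diol (C6–OH, C3–OH, C1–OPMB)
Product: 16 C6 benzoate of 15
Conditions: BzCl, DMAP, pyridine, 0 → 40 °C
Reagents that add atoms: benzoyl chloride, O=C(Cl)c1ccccc1
Why: DMAP-catalysed acylation of the only secondary hydroxyl. The tertiary C3 hydroxyl, axial and next to a quaternary carbon, does not react under these conditions.

Step 10
Reactants: 16 C6 benzoate with C1 PMB ether
Product: 17 C1 alcohol (C6 benzoate, C3–OH, C4 propargyl ether, C7 dioxolanyl)
Conditions: DDQ, CH2Cl2/pH 7 buffer, 0 °C → rt
Reagents that add atoms: none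
Why: Oxidative PMB cleavage by hydride abstraction to the oxocarbenium ion and hydrolysis. The buffered neutral medium leaves the cis benzoate in place, and alkyne, acetonide and tertiary ether are inert to DDQ.

Step 11
Reactants: 17 C1 alcohol
Product: 18 C1 acetate, C6 benzoate (C7 dioxolanyl, C4 propargyl ether)
Conditions: Ac2O, pyridine, DMAP (cat.), CH2Cl2, 0 °C
Reagents that add atoms: acetic anhydride, CC(=O)OC(C)=O
Why: DMAP-catalysed acetylation of the secondary C1 hydroxyl, which is faster than migration of the neighbouring benzoate. The tertiary hydroxyl stays free.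

Step 12
Reactants: 18 acetonide diester
Product: 19 terminal diol on C7 (C1 acetate, C6 benzoate, C4 propargyl ether)
Conditions: AcOH/H2O (4:1), 35 °C
Reagents that add atoms: none
Why: Acid-catalysed hydrolysis of the terminal acetonide. Esters, lactone and the propargylic di-tertiary ether are stable to dilute acetic acid, and the five-membered lactone is favoured over translactonisation to the side-chain hydroxyls.

Step 13
Reactants: 19 terminal diol
Product: 20 C7 vinyl lactone with C4 1,1-dimethylpropargyl ether
Conditions: PPh3, imidazole, I2, toluene, 80 °C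
Reagents that add atoms: none
Why: Garegg–Samuelsson deoxygenation of the vicinal diol to the terminal alkene via the iodophosphonium and vicinal iodide stage. C7 is not involved and keeps its configuration; the hindered tertiary hydroxyl and the terminal alkyne are not attacked.

Step 14
Reactants: 20 C7 vinyl lactone with terminal alkyne
Product: 21 diene with C4 1,1-dimethylallyl ether and C7 vinyl group
Conditions: H2 (1 atm), Pd/CaCO3/Pb(OAc)2 (Lindlar catalyst), quinoline, EtOAc, rt
Reagents that add atoms: none
Why: Lindlar semihydrogenation: the terminal alkyne binds to the poisoned palladium far more strongly than the monosubstituted alkene, so uptake should stop at the allyl ether.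

Step 15
Reactants: 21 diene
Product: 22 CNP0178319.3
Conditions: second-generation Hoveyda–Grubbs catalyst (10 mol%), toluene (2 mM), 80 °C
Reagents that add atoms: none
Why: Ring-closing metathesis: the ether oxygen on C4 and the vinyl group on C7 are cis on the lactone, and 1,1-dimethylallyl ethers are established partners for closing 2,2-dimethyl oxacycles. Loss of ethylene drives the closure, the ring size enforces the Z alkene and high dilution suppresses dimerisation.

## Compound list

1 | ethyl 2-oxobutanoate | CCC(=O)C(=O)OCC | starting material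
2 | ethyl (Z)-2-[(trimethylsilyl)oxy]but-2-enoate | C/C=C(\O[Si](C)(C)C)C(=O)OCC | intermediate
3 | (S)-2,2-dimethyl-1,3-dioxolane-4-carbaldehyde ((S)-glyceraldehyde acetonide) | O=C[C@@H]1COC(C)(C)O1 | starting material
4 | ethyl (4R)-4-[(4S)-2,2-dimethyl-1,3-dioxolan-4-yl]-4-hydroxy-3-methyl-2-oxobutanoate (both C3 epimers; not isolated) | CCOC(=O)C(=O)C(C)[C@@H](O)[C@@H]1COC(C)(C)O1 | intermediate
5 | (5R)-5-[(4S)-2,2-dimethyl-1,3-dioxolan-4-yl]-3-hydroxy-4-methylfuran-2(5H)-one | O=C1O[C@@H]([C@@H]2COC(C)(C)O2)C(C)=C1O | intermediate
6 | 3-chloro-3-methylbut-1-yne | CC(C)(Cl)C#C | starting material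
7 | (5R)-5-[(4S)-2,2-dimethyl-1,3-dioxolan-4-yl]-4-methyl-3-[(2-methylbut-3-yn-2-yl)oxy]furan-2(5H)-one | O=C1O[C@@H]([C@@H]2COC(C)(C)O2)C(C)=C1OC(C)(C)C#C | intermediate
8 | (S)-2-(chloromethyl)oxirane ((S)-epichlorohydrin) | ClC[C@@H]1CO1 | starting material
9 | isopropenylmagnesium bromide | CC(=C)[Mg]Br | starting material
10 | (S)-1-chloro-4-methylpent-4-en-2-ol | ClC[C@@H](O)CC(C)=C | intermediate
11 | (S)-2-(2-methylprop-2-en-1-yl)oxirane (not isolated) | C=C(C)C[C@H]1CO1 | intermediate
12 | (S)-5-methylhexa-1,5-dien-3-ol | C=C[C@@H](O)CC(C)=C | intermediate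
13 | (S)-1-methoxy-4-{[(5-methylhexa-1,5-dien-3-yl)oxy]methyl}benzene | C=C[C@@H](OCc1ccc(OC)cc1)CC(C)=C | intermediate
14 | (S)-2-[(4-methoxybenzyl)oxy]-4-oxopentanal | O=C[C@@H](OCc1ccc(OC)cc1)CC(C)=O | intermediate
15 | (3R,3aS,4R,5S,7S,7aS)-3-[(4S)-2,2-dimethyl-1,3-dioxolan-4-yl]-4,7-dihydroxy-5-[(4-methoxybenzyl)oxy]-3a,7-dimethyl-7a-[(2-methylbut-3-yn-2-yl)oxy]hexahydro-2-benzofuran-1(3H)-one | COc1ccc(CO[C@H]2C[C@](C)(O)[C@]3(OC(C)(C)C#C)C(=O)O[C@@H]([C@@H]4COC(C)(C)O4)[C@]3(C)[C@H]2O)cc1 | intermediate
16 | (3R,3aS,4R,5S,7S,7aS)-3-[(4S)-2,2-dimethyl-1,3-dioxolan-4-yl]-7-hydroxy-5-[(4-methoxybenzyl)oxy]-3a,7-dimethyl-7a-[(2-methylbut-3-yn-2-yl)oxy]-1-oxooctahydro-2-benzofuran-4-yl benzoate | COc1ccc(CO[C@H]2C[C@](C)(O)[C@]3(OC(C)(C)C#C)C(=O)O[C@@H]([C@@H]4COC(C)(C)O4)[C@]3(C)[C@H]2OC(=O)c5ccccc5)cc1 | intermediate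
17 | (3R,3aS,4R,5S,7S,7aS)-3-[(4S)-2,2-dimethyl-1,3-dioxolan-4-yl]-5,7-dihydroxy-3a,7-dimethyl-7a-[(2-methylbut-3-yn-2-yl)oxy]-1-oxooctahydro-2-benzofuran-4-yl benzoate | O[C@H]1C[C@](C)(O)[C@]2(OC(C)(C)C#C)C(=O)O[C@@H]([C@@H]3COC(C)(C)O3)[C@]2(C)[C@H]1OC(=O)c1ccccc1 | intermediate
18 | (3R,3aS,4R,5S,7S,7aS)-5-acetoxy-3-[(4S)-2,2-dimethyl-1,3-dioxolan-4-yl]-7-hydroxy-3a,7-dimethyl-7a-[(2-methylbut-3-yn-2-yl)oxy]-1-oxooctahydro-2-benzofuran-4-yl benzoate | CC(=O)O[C@H]1C[C@](C)(O)[C@]2(OC(C)(C)C#C)C(=O)O[C@@H]([C@@H]3COC(C)(C)O3)[C@]2(C)[C@H]1OC(=O)c1ccccc1 | intermediate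
19 | (3R,3aR,4R,5S,7S,7aS)-5-acetoxy-3-[(1S)-1,2-dihydroxyethyl]-7-hydroxy-3a,7-dimethyl-7a-[(2-methylbut-3-yn-2-yl)oxy]-1-oxooctahydro-2-benzofuran-4-yl benzoate | CC(=O)O[C@H]1C[C@](C)(O)[C@]2(OC(C)(C)C#C)C(=O)O[C@@H]([C@@H](O)CO)[C@]2(C)[C@H]1OC(=O)c1ccccc1 | intermediate
20 | (3S,3aR,4R,5S,7S,7aS)-5-acetoxy-7-hydroxy-3a,7-dimethyl-7a-[(2-methylbut-3-yn-2-yl)oxy]-1-oxo-3-vinyloctahydro-2-benzofuran-4-yl benzoate | CC(=O)O[C@H]1C[C@](C)(O)[C@]2(OC(C)(C)C#C)C(=O)O[C@@H](C=C)[C@]2(C)[C@H]1OC(=O)c1ccccc1 | intermediate
21 | (3S,3aR,4R,5S,7S,7aS)-5-acetoxy-7-hydroxy-3a,7-dimethyl-7a-[(2-methylbut-3-en-2-yl)oxy]-1-oxo-3-vinyloctahydro-2-benzofuran-4-yl benzoate | CC(=O)O[C@H]1C[C@](C)(O)[C@]2(OC(C)(C)C=C)C(=O)O[C@@H](C=C)[C@]2(C)[C@H]1OC(=O)c1ccccc1 | intermediate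
22 | CNP0178319.3: the (3S,3aR,4R,5S,7S,7aS)-5-acetoxy-4-benzoyloxy-7-hydroxy-3a,7-dimethylhexahydro-2-benzofuran-1(3H)-one whose O on C7a and C3 are bridged by C(CH3)2–CH=CH (Z), closing the 2,2-dimethyl-2,5-dihydrooxepine | CC(=O)O[C@H]1C[C@](C)(O)[C@]23OC(C)(C)C=C[C@H](OC2=O)[C@]3(C)[C@H]1OC(=O)c1ccccc1 | target

## Step count and least certain steps

Total step count: 15 (steps 1–3 butenolide arm, steps 4–7 keto aldehyde arm, step 8 annulation, steps 9–15 endgame). Longest linear sequence: 12 steps (4–7, 8, 9–15) from (S)-epichlorohydrin 8.

**Step 8 (carries the label).** Most likely failure: the ketyl is not captured fast enough by the hindered, donor-substituted alkene. Reductive dimerisation or over-reduction of the aldehyde, loss of the PMB oxide from the reduced aldehyde, or closure of the keto aldehyde on itself would then win. After a successful addition the enolate could still undergo a [2,3] shift of the propargyl ether, and the sense at C6 rests on a transition-state model.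

Fallback with known chemistry, setting out from 5 and 14 and returning at 15: the α-oxygen is left out of the acceptor, so the annulation falls into the documented class of samarium ketyl additions to β-substituted butenolides, and is put back afterwards. 5 is converted into the enol triflate F1 (Tf2O, pyridine) and reduced (Pd(OAc)2, PPh3, HCO2H, Et3N) to the 3-unsubstituted butenolide F2. The same SmI2 annulation of F2 with 14 should give the C4–H lactone F3 with the same sense at C3, C5 and C6. Both hydroxyls are silylated (TESOTf, 2,6-lutidine) to the bis(triethylsilyl) ether F4. Its potassium enolate (KN(SiMe3)2, −78 °C) is hydroxylated with 2-(phenylsulfonyl)-3-phenyloxaziridine on the convex face to the C4 hydroxy lactone F5. A Nicholas reaction with the cobalt–alkynol complex F6 (from 2-methylbut-3-yn-2-ol and Co2(CO)8; BF3·OEt2) gives the complexed ether F7, with the C3 silyl ether blocking the neighbouring hydroxyl. (NH4)2Ce(NO3)6 releases the alkyne F8 and HF·pyridine removes both silyl groups to give 15. The detour is six operations longer and brings back the etherification of a hindered tertiary hydroxyl, which is why it is only the reserve.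

**Step 3.** Most likely failure: alkylation through carbon or [3,3] rearrangement of the propargyl vinyl ether, base-induced epimerisation at the γ-carbon, or stalling of the copper cycle with an enol in place of a phenol.

Fallback, from 5 back to 7: Nicholas etherification of 5 with complex F6 (BF3·OEt2, CH2Cl2, −20 °C) gives the cobalt-complexed enol ether F9, whose complexed alkyne cannot enter a sigmatropic shift. (NH4)2Ce(NO3)6 in acetone at 0 °C then releases 7.

**Step 13.** Most likely failure: incomplete deoxygenation at the hindered secondary carbinol, or substitution or elimination at the tertiary C3 hydroxyl at 80 °C.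

Fallback, from 19 back to 20: 19 is converted with 1,1′-thiocarbonyldiimidazole into the cyclic thiocarbonate F10, which is fragmented with 1,3-dimethyl-2-phenyl-1,3,2-diazaphospholidine at 40 °C (Corey–Winter olefination).

**Step 15.** Most likely failure: slow loading of ruthenium onto two alkenes that each have a fully substituted allylic carbon, with oligomerisation or alkene isomerisation taking over, aggravated by the strain of the bridged ring.

Fallback, from 21 to 22: the C=C is made by reductive coupling instead of metathesis. Ozonolysis of 21 gives the dialdehyde F11. SmI2 pinacol cyclisation at −78 °C should give the ring cis-diol F12. 1,1′-Thiocarbonyldiimidazole converts it into the thiocarbonate F13, and the same diazaphospholidine fragmentation gives the Z alkene of 22.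

## Further compounds

F1 | step 8 | (5R)-5-[(4S)-2,2-dimethyl-1,3-dioxolan-4-yl]-4-methyl-2-oxo-2,5-dihydrofuran-3-yl trifluoromethanesulfonate (enol triflate) | O=C1O[C@@H]([C@@H]2COC(C)(C)O2)C(C)=C1OS(=O)(=O)C(F)(F)F
F2 | step 8 | (5R)-5-[(4S)-2,2-dimethyl-1,3-dioxolan-4-yl]-4-methylfuran-2(5H)-one (3-unsubstituted butenolide) | O=C1O[C@@H]([C@@H]2COC(C)(C)O2)C(C)=C1
F3 | step 8 | C4–H lactone: analogue of 15 with hydrogen in place of the C4 ether, H cis to the C5 methyl | COc1ccc(CO[C@H]2C[C@](C)(O)[C@@H]3C(=O)O[C@@H]([C@@H]4COC(C)(C)O4)[C@]3(C)[C@H]2O)cc1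
F4 | step 8 | bis(triethylsilyl) ether of F3 (C3 and C6 oxygens) | COc1ccc(CO[C@H]2C[C@](C)(O[Si](CC)(CC)CC)[C@@H]3C(=O)O[C@@H]([C@@H]4COC(C)(C)O4)[C@]3(C)[C@H]2O[Si](CC)(CC)CC)cc1
F5 | step 8 | C4 hydroxy lactone (C3, C6 bis(triethylsilyl) ether) | COc1ccc(CO[C@H]2C[C@](C)(O[Si](CC)(CC)CC)[C@]3(O)C(=O)O[C@@H]([C@@H]4COC(C)(C)O4)[C@]3(C)[C@H]2O[Si](CC)(CC)CC)cc1
F6 | step 8 | cobalt–alkynol complex Co2(CO)6(HC≡CC(CH3)2OH) | CC(C)(O)C12C3[Co]1(=C=O)(=C=O)(=C=O)[Co]23(=C=O)(=C=O)=C=O
F7 | step 8 | Co2(CO)6 complex of the C4 1,1-dimethylpropargyl ether of F5 (complexed ether) | COc1ccc(CO[C@H]2C[C@](C)(O[Si](CC)(CC)CC)[C@]3(OC(C)(C)C56C7[Co]5(=C=O)(=C=O)(=C=O)[Co]67(=C=O)(=C=O)=C=O)C(=O)O[C@@H]([C@@H]4COC(C)(C)O4)[C@]3(C)[C@H]2O[Si](CC)(CC)CC)cc1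
F8 | step 8 | C3, C6 bis(triethylsilyl) ether of 15 (alkyne) | COc1ccc(CO[C@H]2C[C@](C)(O[Si](CC)(CC)CC)[C@]3(OC(C)(C)C#C)C(=O)O[C@@H]([C@@H]4COC(C)(C)O4)[C@]3(C)[C@H]2O[Si](CC)(CC)CC)cc1
F9 | step 3 | Co2(CO)6 complex of 7 (cobalt-complexed enol ether) | O=C1O[C@@H]([C@@H]2COC(C)(C)O2)C(C)=C1OC(C)(C)C34C5[Co]3(=C=O)(=C=O)(=C=O)[Co]45(=C=O)(=C=O)=C=O
F10 | step 13 | cyclic thiocarbonate of diol 19 | CC(=O)O[C@H]1C[C@](C)(O)[C@]2(OC(C)(C)C#C)C(=O)O[C@@H]([C@@H]3COC(=S)O3)[C@]2(C)[C@H]1OC(=O)c1ccccc1
F11 | step 15 | dialdehyde from 21 (C7 formyl, C4 O–C(CH3)2–CHO) | CC(=O)O[C@H]1C[C@](C)(O)[C@]2(OC(C)(C)C=O)C(=O)O[C@@H](C=O)[C@]2(C)[C@H]1OC(=O)c1ccccc1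
F12 | step 15 | cis-diol of the oxepane ring (configuration of the two new carbinols cis, not assigned) | CC(=O)O[C@H]1C[C@](C)(O)[C@]23OC(C)(C)C(O)C(O)[C@H](OC2=O)[C@]3(C)[C@H]1OC(=O)c1ccccc1
F13 | step 15 | cyclic thiocarbonate of F12 | CC(=O)O[C@H]1C[C@](C)(O)[C@]23OC(C)(C)C4OC(=S)OC4[C@H](OC2=O)[C@]3(C)[C@H]1OC(=O)c1ccccc1
A1 | alternative 1 | lactone-bridged bicyclo[2.2.2]octene Diels–Alder adduct | O=C1O[C@@H]2C=C(C)[C@@]1(O)[C@](C)(C=O)[C@H]2OC(=O)c3ccccc3
A2 | alternative 1 | 3-hydroxy-4-methyl-2H-pyran-2-one | CC1=C(O)C(=O)OC=C1
A3 | alternative 1 | (E)-3-(benzoyloxy)-2-methylprop-2-enal | O=C/C(C)=C/OC(=O)c1ccccc1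
A4 | alternative 2 | hydroxy oxepane lactone (C3 triethylsilyl ether) | CC(=O)O[C@H]1C[C@](C)(O[Si](CC)(CC)CC)[C@]23OC(C)(C)[C@H](O)C[C@H](OC2=O)[C@]3(C)[C@H]1OC(=O)c1ccccc1
A5 | alternative 2 | epoxy alcohol precursor (free C4 hydroxyl, (3,3-dimethyloxiranyl)methyl on C7) | CC(=O)O[C@H]1C[C@](C)(O[Si](CC)(CC)CC)[C@]2(O)C(=O)O[C@@H](C[C@H]3OC3(C)C)[C@]2(C)[C@H]1OC(=O)c1ccccc1
A6 | alternative 3 | tricyclic homoallylic alcohol with exocyclic methylene | O[C@H]1CC(=C)[C@]23OC(C)(C)C=C[C@H](OC2=O)[C@]3(C)[C@H]1OC(=O)c1ccccc1
A7 | alternative 3 | isopropenyl aldehyde precursor (oxepine lactone with C4 isopropenyl and C5 benzoyloxyacetaldehyde arm) | C=C(C)[C@]23OC(C)(C)C=C[C@H](OC2=O)[C@]3(C)[C@H](C=O)OC(=O)c1ccccc1
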